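## Analysis of the target

The target 29 is a trans-fused hydroazulene. Ring A is the seven-membered ring (C1, C5, C6, C7, C8, C9, C10) and ring B the five-membered ring (C1 to C5). The daucane locants are used for every bicyclic compound below: C1 is the quaternary fusion carbon with the methyl group, C4 the ester carbinol, C5 the fusion CH, C6 the carbinol, C7=C8 the alkene with methyl on C8, C9 the ketone. β is the face of the C1 methyl group.

There are four stereocentres, (1R,4R,5S,6S). The C1 methyl and the C4 acyloxy group lie on the β face; the C5 hydrogen, the C4 isopropyl group and the C6 hydroxyl lie on the α face. Ring A carries a γ-hydroxy enone (C6–OH, C7=C8, C9=O), which can isomerise to the 1,4-diketone or lose water. Ring B carries a 4-hydroxybenzoate on a tertiary alcohol flanked by an isopropyl group and the ring fusion, while the more accessible secondary C6 hydroxyl and the phenol stay free.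

The hard points are the trans 5–7 fusion next to a quaternary carbon, the contiguous C4–C5–C6 array, the need to tell the two carbonyl-level carbons C4 and C9 apart, and acylation of the hindered C4 oxygen without touching C6. The strategy rests on one relationship: C9 is tied to C5 through C10 and C1, and C6, C7, C8 form an unsaturated chain on C5. An acyl metal hydride generated at C9 is therefore held on the C10 face of C1, can hand its hydrogen to C5 from that face and then bond to C8. That closes ring A, places the C9 ketone and the C6=C7 alkene, and sets the ring fusion.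

## Retrosynthetic reasoning

**29 back to 26.** The phenol is freed last from silyl ether 28. The γ-hydroxy enone of 28 is traced to the β,γ-epoxy ketone 27 by cutting the C7–O bond (enolate-driven epoxide opening), and 27 to the β,γ-unsaturated ketone 26 by epoxidation of C6=C7. The sensitive hydroxy enone then exists only at the very end, the C6 hydroxyl never needs protection, and it is not present when the ester is made. The forward epoxidation has to come from the α face; both C8 epimers give the same enone.

**26 back to 20 and 23.** The ester C–O bond is cut to the tertiary alcohol 20 and the acid chloride 24, made from acid 23, which comes from 21 through 22. Acylation of so hindered an alcohol needs its alkoxide, so no enolisable ketone may be present; C9 is therefore a ketal at this stage (25) and is released afterwards to give 26.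

**20 back to 19.** The C4–isopropyl bond is cut. This is done in the bicycle because only there do the two faces of the C4 carbonyl differ clearly: the C1 methyl group sits 1,3 to C4 on the β face. In any monocyclic precursor the methyl group and the two-carbon arm on C1 are too alike. The forward addition must come from the α face, which puts oxygen β.

**19 back to 16.** These are changes of functional group only, made so that C4 is the sole carbonyl when the isopropyl group arrives. C9 is ketalised (17), the C4 silyl ether is removed (18) and C4 is oxidised under neutral conditions (19). C4 is carried as a silyl ether and not at the ketone level for two reasons. A C4 ketal would have to be removed by acid beside a C6=C7 alkene and a labile C5 hydrogen. It could also not be distinguished from a C9 ketal.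

**16 back to 15.** The C8–C9 bond is cut, which opens ring A to the dienal 15. This is the only disconnection that uses the C9-to-C5 relationship: the forward step forms ring A, the C9 ketone and the C5 stereocentre together, from a precursor that contains no stereocentre other than C1 and the temporary one at C4.

**15 back to 12.** The aldehyde is taken back to the primary alcohol 14 and this to the vinyl group of 12 (through borane 13). A vinyl group is the simplest two-carbon unit that can be put on a quaternary carbon enantioselectively, and it can be told apart from the more substituted diene.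

**12 back to 10.** The silyl ether comes from alcohol 11 and this from dienone 10. A C4 ketone conjugated to the diene would send a metal hydride to the wrong carbon, and ketalising such a dienone risks double-bond migration. The reduction is catalyst-controlled and puts the oxygen on the β face, so that the α face stays free for the metal in the key step.

**10 back to 5 and 6.** The C5=C6 bond is cut (aldol condensation with 6, through 7, 8 and 9). The enolate must lie at C5, the more hindered α-carbon; only a conjugate addition to 1 delivers it there. The silicon on the vinyl group is lost between 9 and 10.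

**5 back to 1 and 2.** The C1–vinyl bond is cut. A catalytic enantioselective conjugate addition of the vinylalane 3 (from 2) to 1 sets C1, and the aluminium enolate 4 is trapped as 5. The silicon substituent is what makes a vinyl-type aluminium reagent readily available.

## Alternatives that were turned down

**Alternative 1:** Büchner ring expansion.
- Disconnection: C5–C1 and C5–C6; C5 is a carbene carbon inserted into the ipso–ortho bond of a benzene ring that becomes ring A.
- Forward key step: diazoketone A1 is decomposed by a chiral copper or dirhodium catalyst, the carbenoid cyclopropanates the arene and the norcaradiene opens to azulenone A2.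
- For: both rings arise in one step from a simple arene, and the C8 methyl and the C9 oxygen come with the arene. On speed of ring construction this is stronger than the chosen route.
- Against: C1 is left trigonal in A2, so the angular methyl group and the trans fusion must be added later by a conjugate addition of uncertain facial sense. The C5 hydrogen of A2 is α to the ketone and doubly allylic, so the single epimer is easily lost. The two ortho positions of A1 are not equivalent. The triene of A2 needs several selective reductions.
- Comparison: the chosen route is longer to the bicycle, but it fixes C1 first by a catalyst-controlled reaction and lets the tether pass that information to C5.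

**Alternative 2:** three-component coupling on a cyclopentenone.
- Disconnection: C5–C6 and C1–C10.
- Forward key step: a vinyl cuprate adds to C5 of enone A3 anti to the silyloxy group, and the enolate is alkylated at C1 with tert-butyl bromoacetate anti to the new vinyl group, giving A4.
- For: the trans relationship of C1 and C5 comes from well-understood substrate control and an enantiopure enone; no asymmetric catalyst is needed. On certainty of the ring-fusion configuration this is at least as strong as the hydride relay.
- Against: no ring is closed. The ketone of A4 sits at C2 and must be deleted. The alkylation makes a quaternary carbon from a tetrasubstituted enolate that can equilibrate and expel the β-silyloxy group. Ring A still needs C8, a ring closure and both of its oxygens.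
- Comparison: the chosen route closes ring A, places C9=O and C6=C7 and sets C5 in one catalytic step.

**Alternative 3:** polarised Nazarov cyclisation.
- Disconnection: C1–C2.
- Forward key step: a chiral copper Lewis acid binds the β-keto ester of divinyl ketone A5, conrotatory closure forms ring B and the quaternary C1, and loss of a proton from C6 gives enone A6.
- For: ring B and C1 are made in one enantioselective step, and C4 (ketone) and C9 (ketal) arrive already differentiated. On that point it is stronger than the chosen route, which spends steps 10 to 12 and 16 on the same distinction.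
- Against: the seven-membered ring must be built beforehand. C5 ends trigonal, so the trans fusion has to be set later by a reduction. The C8 methyl, the C7=C8 alkene and the C6 oxygen are all missing. Closure onto a fully substituted alkene terminus is the slow case of this reaction, and the C3 ester must be removed.
- Comparison: the chosen route leaves ring A with all its carbons and the right unsaturation directly after the key step.

Key step: step 9

Remark on the chemistry: step 9 should give both C8 epimers; they are carried together because C8 becomes trigonal in step 18, so the SMILES strings of 16 to 27 leave C8 undefined.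

## Route

Step 1
Reactants: 1 3-methylcyclopent-2-en-1-one; 2 ethynyltrimethylsilane
Product: 5 (S)-triethyl({3-methyl-3-[1-(trimethylsilyl)ethenyl]cyclopent-1-en-1-yl}oxy)silane, via vinylalane 3 (not isolated), via aluminium enolate 4 (not isolated)
Conditions: 2, i-Bu2AlH, hexanes, 55 °C; then 1, Cu(OTf)2 (5 mol %), chiral sulfonate-bearing N-heterocyclic carbene ligand (5 mol %), THF, −78 → −50 °C; then Et3SiOTf, −78 → 0 °C
Reagents that add atoms: triethylsilyl trifluoromethanesulfonate, CC[Si](CC)(CC)OS(=O)(=O)C(F)(F)F
Why: Hydroalumination puts aluminium on the silicon-bearing carbon, and copper–carbene-catalysed enantioselective conjugate addition of such silicon-substituted vinylalanes to 3-substituted cyclopentenones is a known route to a vinyl-bearing quaternary carbon; C1 is set by the catalyst (ligand enantiomer chosen for S). O-Silylation of the aluminium enolate keeps the enolate at C5, which no later enolisation could provide.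

Step 2
Reactants: 5 (S)-triethyl({3-methyl-3-[1-(trimethylsilyl)ethenyl]cyclopent-1-en-1-yl}oxy)silane; 6 (E)-but-2-enal
Product: 7 (3S)-2-[(E)-1-hydroxybut-2-en-1-yl]-3-methyl-3-[1-(trimethylsilyl)ethenyl]cyclopentan-1-one (diastereomers at C2 and at the carbinol carbon)
Conditions: 6, BF3·OEt2, CH2Cl2, −78 °C; aq. NaHCO3
Reagents that add atoms: none
Why: Mukaiyama aldol addition: the activated aldehyde can only bond to C5 of the silyl enol ether, and without base there is no enolate equilibration; 1,2-addition to the enal is the normal course. The two new stereocentres disappear in step 3.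

Step 3
Reactants: 7 (3S)-2-[(E)-1-hydroxybut-2-en-1-yl]-3-methyl-3-[1-(trimethylsilyl)ethenyl]cyclopentan-1-one
Product: 9 (2E,3S)-2-[(2E)-but-2-en-1-ylidene]-3-methyl-3-[1-(trimethylsilyl)ethenyl]cyclopentan-1-one, via mesylate 8 (not isolated)
Conditions: MsCl, Et3N, CH2Cl2, 0 °C; then DBU, 0 °C → rt
Reagents that add atoms: none
Why: Mesylation and base-induced elimination through the C5 enolate (E1cB). The dienone should form with C7 anti to the carbonyl group, the usual thermodynamic geometry of 2-alkylidene cyclopentanones; either geometry would serve, since C5 becomes tetrahedral in step 9.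

Step 4
Reactants: 9 (2E,3S)-2-[(2E)-but-2-en-1-ylidene]-3-methyl-3-[1-(trimethylsilyl)ethenyl]cyclopentan-1-one
Product: 10 (2E,3R)-2-[(2E)-but-2-en-1-ylidene]-3-ethenyl-3-methylcyclopentan-1-one
Conditions: CF3CO2H, CH2Cl2, 0 °C → rt
Reagents that add atoms: none
Why: Protodesilylation of a vinylsilane: protonation at the silicon-bearing carbon gives a β-silyl-stabilised cation that loses silicon to trifluoroacetate. The conjugated ketone tolerates the acid and the quaternary centre is untouched (the descriptor changes only through ligand priorities).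

Step 5
Reactants: 10 (2E,3R)-2-[(2E)-but-2-en-1-ylidene]-3-ethenyl-3-methylcyclopentan-1-one
Product: 11 (1S,2E,3R)-2-[(2E)-but-2-en-1-ylidene]-3-ethenyl-3-methylcyclopentan-1-ol
Conditions: (R)-1-methyl-3,3-diphenyltetrahydro-1H,3H-pyrrolo[1,2-c][1,3,2]oxazaborole (20 mol %), catecholborane, toluene, −78 °C
Reagents that add atoms: none
Why: Corey–Bakshi–Shibata reduction with the alkylidene side as the large group and the CH2 side as the small one; the (R)-catalyst should give the (S)-alcohol, oxygen on the face of the C1 methyl group. At −78 °C catecholborane reduces the bound ketone 1,2 and leaves the vinyl group and the diene alone; any minor C1 enantiomer becomes a separable diastereomer here.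

Step 6
Reactants: 11 (1S,2E,3R)-2-[(2E)-but-2-en-1-ylidene]-3-ethenyl-3-methylcyclopentan-1-ol
Product: 12 tert-butyl{[(1S,2E,3R)-2-[(2E)-but-2-en-1-ylidene]-3-ethenyl-3-methylcyclopentyl]oxy}dimethylsilane
Conditions: t-BuMe2SiCl, imidazole, DMF, rt
Reagents that add atoms: tert-butyldimethylsilyl chloride, CC(C)(C)[Si](C)(C)Cl
Why: Standard silylation under basic conditions, which the acid-labile dienylic alcohol tolerates. The ether keeps C4 tetrahedral and inert through steps 7 to 10.

Step 7
Reactants: 12 tert-butyl{[(1S,2E,3R)-2-[(2E)-but-2-en-1-ylidene]-3-ethenyl-3-methylcyclopentyl]oxy}dimethylsilane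
Product: 14 2-[(1R,2E,3S)-2-[(2E)-but-2-en-1-ylidene]-3-[(tert-butyldimethylsilyl)oxy]-1-methylcyclopentyl]ethan-1-ol, via alkylborane 13 (not isolated)
Conditions: 9-BBN, THF, 0 °C → rt; then NaOH, H2O2, 0 °C
Reagents that add atoms: hydrogen peroxide, OO
Why: Hydroboration–oxidation: 9-BBN adds to the monosubstituted vinyl group far faster than to the di- and trisubstituted alkenes of the conjugated diene and places boron on the terminal carbon. Alkaline peroxide gives the primary alcohol and leaves the silyl ether intact.

Step 8
Reactants: 14 2-[(1R,2E,3S)-2-[(2E)-but-2-en-1-ylidene]-3-[(tert-butyldimethylsilyl)oxy]-1-methylcyclopentyl]ethan-1-ol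
Product: 15 2-[(1R,2E,3S)-2-[(2E)-but-2-en-1-ylidene]-3-[(tert-butyldimethylsilyl)oxy]-1-methylcyclopentyl]acetaldehyde
Conditions: Dess–Martin periodinane, NaHCO3, CH2Cl2, 0 °C → rt
Reagents that add atoms: none
Why: Dess–Martin oxidation of a primary alcohol under buffered conditions; the aldehyde has no α-stereocentre and the dienylic silyl ether sees no acid.

Step 9
Reactants: 15 2-[(1R,2E,3S)-2-[(2E)-but-2-en-1-ylidene]-3-[(tert-butyldimethylsilyl)oxy]-1-methylcyclopentyl]acetaldehyde
Product: 16 (1R,4S,5R)-4β-(tert-butyldimethylsilyloxy)-1β,8-dimethyl-5αH-hydroazul-6-en-9-one (daucane locants; both C8 epimers)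
Conditions: [Rh(dppe)]ClO4 (10 mol %; dppe = Ph2PCH2CH2PPh2), ClCH2CH2Cl, 65 °C
Reagents that add atoms: none
Why: Oxidative addition of the aldehyde C–H bond to cationic monovalent rhodium gives an acyl rhodium hydride held beside the diene by the C9–C10–C1 tether. Syn insertion of C5=C6 into Rh–H puts hydrogen on C5 and rhodium on C6, where it becomes an allyl complex over C6–C8; C–C reductive elimination at C8 forms C9–C8 and frees the catalyst. The closest known reaction type is the cationic rhodium–diphosphine-catalysed intramolecular hydroacylation of 4,6-dienals to cyclohept-3-enones; 15 is such a dienal with its proximal alkene exocyclic on ring B. Ring A closes by reductive elimination from an eight-membered acyl allyl rhodacycle, the acyl carbon joining the far diene terminus. C5 is set by the substrate: the metal hydride is bound through C10 to the α face of quaternary C1 and cannot reach the other face of the exocyclic alkene, so hydrogen arrives cis to C10 and trans to the methyl group, which is the trans fusion; the β-silyloxy group at C4 leaves that face open. C8 is not controlled, and both epimers converge in step 18. The step needs seven-ring closure to beat CO loss and closure at C6: closure at C6 would give a strained trans-fused bicyclo[3.3.0]octanone, the diene offers the allyl shift to C8, a chelating diphosphine on cationic rhodium is the catalyst type that holds back decarbonylation, and the quaternary C1 keeps the chain ends together.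

Step 10
Reactants: 16 (1R,4S,5R)-4β-(tert-butyldimethylsilyloxy)-1β,8-dimethyl-5αH-hydroazul-6-en-9-one
Product: 17 (1R,4S,5R)-4β-(tert-butyldimethylsilyloxy)-9,9-(ethylenedioxy)-1β,8-dimethyl-5αH-hydroazul-6-ene
Conditions: Me3SiOCH2CH2OSiMe3, Me3SiOTf (5 mol %), CH2Cl2, −78 → −20 °C
Reagents that add atoms: 1,2-bis(trimethylsilyloxy)ethane, C[Si](C)(C)OCCO[Si](C)(C)C
Why: Ketalisation under aprotic conditions with the bis-silyl ether of the diol and catalytic silyl triflate; at low temperature the β,γ-double bond does not move and the secondary silyl ether survives. It masks C9 so that C4 can become the only carbonyl group.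

Step 11
Reactants: 17 (1R,4S,5R)-4β-(tert-butyldimethylsilyloxy)-9,9-(ethylenedioxy)-1β,8-dimethyl-5αH-hydroazul-6-ene
Product: 18 (1R,4S,5R)-9,9-(ethylenedioxy)-1β,8-dimethyl-5αH-hydroazul-6-en-4β-ol
Conditions: Bu4NF, THF, 0 °C → rt
Reagents that add atoms: none
Why: Fluoride cleavage of the silyl ether; ketal and alkene are inert.

Step 12
Reactants: 18 (1R,4S,5R)-9,9-(ethylenedioxy)-1β,8-dimethyl-5αH-hydroazul-6-en-4β-ol
Product: 19 (1R,5R)-9,9-(ethylenedioxy)-1β,8-dimethyl-5αH-hydroazul-6-en-4-one
Conditions: Dess–Martin periodinane, NaHCO3, CH2Cl2, 0 °C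
Reagents that add atoms: none
Why: Dess–Martin oxidation under neutral buffered conditions gives the β,γ-unsaturated cyclopentanone without acid or base that could move C6=C7 or epimerise C5; 19 is used at once.

Step 13
Reactants: 19 (1R,5R)-9,9-(ethylenedioxy)-1β,8-dimethyl-5αH-hydroazul-6-en-4-one
Product: 20 (1R,4R,5R)-9,9-(ethylenedioxy)-4α-isopropyl-1β,8-dimethyl-5αH-hydroazul-6-en-4β-ol
Conditions: i-PrMgCl, CeCl3, THF, −78 → 0 °C
Reagents that add atoms: isopropylmagnesium chloride, CC(C)[Mg]Cl
Why: Organocerium addition to an enolisable ketone: the reagent is nucleophilic but weakly basic, which holds back enolisation towards C5 and hydride transfer from the isopropyl group. Attack should come from the α face, anti to the C1 methyl group that lies 1,3 to C4, so the hydroxyl ends β and the isopropyl group α as in the target.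

Step 14
Reactants: 21 4-hydroxybenzoic acid
Product: 23 4-[(triisopropylsilyl)oxy]benzoic acid, via bis-silyl compound 22 (not isolated)
Conditions: i-Pr3SiCl (2.2 equiv), imidazole, DMF, rt; then K2CO3, THF–MeOH–H2O, rt; acidify to pH 4
Reagents that add atoms: triisopropylsilyl chloride, CC(C)[Si](Cl)(C(C)C)C(C)C
Why: Silylation of phenol and acid, then selective hydrolysis of the far more labile silyl ester by carbonate. The aryl triisopropylsilyl ether should withstand this and steps 15 to 17.

Step 15
Reactants: 20 (1R,4R,5R)-9,9-(ethylenedioxy)-4α-isopropyl-1β,8-dimethyl-5αH-hydroazul-6-en-4β-ol; 23 4-[(triisopropylsilyl)oxy]benzoic acid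
Product: 25 (1R,4R,5R)-9,9-(ethylenedioxy)-4α-isopropyl-1β,8-dimethyl-5αH-hydroazul-6-en-4β-yl 4-[(triisopropylsilyl)oxy]benzoate, via acid chloride 24 (not isolated)
Conditions: 23, (COCl)2, DMF (cat.), CH2Cl2, 0 °C → rt, evaporate; 20, n-BuLi, THF, −78 °C; then 24, −78 °C → rt
Reagents that add atoms: none
Why: The acid is turned into its chloride and the lithium alkoxide of the tertiary alcohol is O-acylated, the classical route to esters of hindered tertiary alcohols. With C9 as a ketal there is no enolisable carbonyl for the base, and the C6 oxygen does not exist yet, so no choice between hydroxyl groups arises.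

Step 16
Reactants: 25 (1R,4R,5R)-9,9-(ethylenedioxy)-4α-isopropyl-1β,8-dimethyl-5αH-hydroazul-6-en-4β-yl 4-[(triisopropylsilyl)oxy]benzoate
Product: 26 (1R,4R,5R)-4α-isopropyl-1β,8-dimethyl-9-oxo-5αH-hydroazul-6-en-4β-yl 4-[(triisopropylsilyl)oxy]benzoate
Conditions: pyridinium p-toluenesulfonate, acetone–H2O, rt
Reagents that add atoms: water, O
Why: Mild acid-catalysed hydrolysis of the dioxolane; the pyridinium salt opens the ketal but should be too weak to enolise the β,γ-unsaturated ketone into conjugation. The tertiary aryl ester and the aryl silyl ether are stable.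

Step 17
Reactants: 26 (1R,4R,5R)-4α-isopropyl-1β,8-dimethyl-9-oxo-5αH-hydroazul-6-en-4β-yl 4-[(triisopropylsilyl)oxy]benzoate
Product: 27 (1R,4R,5S,6R,7S)-6α,7α-epoxy-4α-isopropyl-1β,8-dimethyl-9-oxo-5αH-hydroazulen-4β-yl 4-[(triisopropylsilyl)oxy]benzoate
Conditions: m-CPBA, NaHCO3, CH2Cl2, 0 °C
Reagents that add atoms: 3-chloroperoxybenzoic acid, OOC(=O)c1cccc(Cl)c1
Why: Prilezhaev epoxidation of the cis-disubstituted alkene, much faster than Baeyer–Villiger oxidation of the ketone at 0 °C with buffer. The β face of C6=C7 is screened by the C1 methyl group and by the C4 acyloxy group, which is nearly eclipsed with C6, so the peracid should add from the α face and fix the C6 oxygen.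

Step 18
Reactants: 27 (1R,4R,5S,6R,7S)-6α,7α-epoxy-4α-isopropyl-1β,8-dimethyl-9-oxo-5αH-hydroazulen-4β-yl 4-[(triisopropylsilyl)oxy]benzoate
Product: 29 (1R,4R,5S,6S)-6α-hydroxy-4α-isopropyl-1β,8-dimethyl-9-oxo-5αH-hydroazul-7-en-4β-yl 4-hydroxybenzoate (the target), via silyl ether 28 (not isolated)
Conditions: DBU, THF, 0 °C; then AcOH, Bu4NF, 0 °C
Reagents that add atoms: none
Why: E1cB opening of a β,γ-epoxy ketone: the C8 enolate from either C8 epimer expels the C7–O bond and gives the γ-hydroxy enone with the C6–O bond untouched. Buffered fluoride then removes the aryl silyl ether; the hindered tertiary ester does not react.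

## Compound list

1 | 3-methylcyclopent-2-en-1-one | CC1=CC(=O)CC1 | starting material
2 | ethynyltrimethylsilane | C#C[Si](C)(C)C | starting material
3 | vinylalane (not isolated): diisobutyl[1-(trimethylsilyl)ethenyl]aluminium | C=C([Si](C)(C)C)[Al](CC(C)C)CC(C)C | intermediate
4 | aluminium enolate (not isolated): diisobutylaluminium enolate of (S)-3-methyl-3-[1-(trimethylsilyl)ethenyl]cyclopentanone, enolate double bond towards the quaternary carbon | C=C([Si](C)(C)C)[C@@]1(C)CCC(O[Al](CC(C)C)CC(C)C)=C1 | intermediate
5 | (S)-triethyl({3-methyl-3-[1-(trimethylsilyl)ethenyl]cyclopent-1-en-1-yl}oxy)silane | C=C([Si](C)(C)C)[C@@]1(C)CCC(O[Si](CC)(CC)CC)=C1 | intermediate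
6 | (E)-but-2-enal | C/C=C/C=O | starting material
7 | (3S)-2-[(E)-1-hydroxybut-2-en-1-yl]-3-methyl-3-[1-(trimethylsilyl)ethenyl]cyclopentan-1-one, diastereomers at C2 and the carbinol carbon | C=C([Si](C)(C)C)[C@@]1(C)CCC(=O)C1C(O)/C=C/C | intermediate
8 | mesylate (not isolated): methanesulfonate of 7 | C=C([Si](C)(C)C)[C@@]1(C)CCC(=O)C1C(OS(C)(=O)=O)/C=C/C | intermediate
9 | (2E,3S)-2-[(2E)-but-2-en-1-ylidene]-3-methyl-3-[1-(trimethylsilyl)ethenyl]cyclopentan-1-one | C=C([Si](C)(C)C)[C@@]1(C)CCC(=O)/C1=C/C=C/C | intermediate
10 | (2E,3R)-2-[(2E)-but-2-en-1-ylidene]-3-ethenyl-3-methylcyclopentan-1-one | C=C[C@@]1(C)CCC(=O)/C1=C/C=C/C | intermediate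
11 | (1S,2E,3R)-2-[(2E)-but-2-en-1-ylidene]-3-ethenyl-3-methylcyclopentan-1-ol | C=C[C@@]1(C)CC[C@H](O)/C1=C/C=C/C | intermediate
12 | tert-butyl{[(1S,2E,3R)-2-[(2E)-but-2-en-1-ylidene]-3-ethenyl-3-methylcyclopentyl]oxy}dimethylsilane | C=C[C@@]1(C)CC[C@H](O[Si](C)(C)C(C)(C)C)/C1=C/C=C/C | intermediate
13 | alkylborane (not isolated): B-alkyl-9-borabicyclo[3.3.1]nonane from 12, boron on the terminal carbon of the former vinyl group | C1CCC2CCCC1B2CC[C@@]1(C)CC[C@H](O[Si](C)(C)C(C)(C)C)/C1=C/C=C/C | intermediate
14 | 2-[(1R,2E,3S)-2-[(2E)-but-2-en-1-ylidene]-3-[(tert-butyldimethylsilyl)oxy]-1-methylcyclopentyl]ethan-1-ol | OCC[C@@]1(C)CC[C@H](O[Si](C)(C)C(C)(C)C)/C1=C/C=C/C | intermediate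
15 | 2-[(1R,2E,3S)-2-[(2E)-but-2-en-1-ylidene]-3-[(tert-butyldimethylsilyl)oxy]-1-methylcyclopentyl]acetaldehyde | O=CC[C@@]1(C)CC[C@H](O[Si](C)(C)C(C)(C)C)/C1=C/C=C/C | intermediate
16 | (1R,4S,5R)-4β-(tert-butyldimethylsilyloxy)-1β,8-dimethyl-5αH-hydroazul-6-en-9-one, both C8 epimers | CC1C=C[C@@H]2[C@](C)(CC[C@@H]2O[Si](C)(C)C(C)(C)C)CC1=O | intermediate
17 | (1R,4S,5R)-4β-(tert-butyldimethylsilyloxy)-9,9-(ethylenedioxy)-1β,8-dimethyl-5αH-hydroazul-6-ene | CC1C=C[C@@H]2[C@](C)(CC[C@@H]2O[Si](C)(C)C(C)(C)C)CC13OCCO3 | intermediate
18 | (1R,4S,5R)-9,9-(ethylenedioxy)-1β,8-dimethyl-5αH-hydroazul-6-en-4β-ol | CC1C=C[C@@H]2[C@](C)(CC[C@@H]2O)CC13OCCO3 | intermediate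
19 | (1R,5R)-9,9-(ethylenedioxy)-1β,8-dimethyl-5αH-hydroazul-6-en-4-one | CC1C=C[C@@H]2[C@](C)(CCC2=O)CC13OCCO3 | intermediate
20 | (1R,4R,5R)-9,9-(ethylenedioxy)-4α-isopropyl-1β,8-dimethyl-5αH-hydroazul-6-en-4β-ol | CC1C=C[C@@H]2[C@](C)(CC[C@@]2(O)C(C)C)CC13OCCO3 | intermediate
21 | 4-hydroxybenzoic acid | OC(=O)c1ccc(O)cc1 | starting material
22 | bis-silyl compound (not isolated): triisopropylsilyl 4-[(triisopropylsilyl)oxy]benzoate | CC(C)[Si](C(C)C)(C(C)C)OC(=O)c1ccc(O[Si](C(C)C)(C(C)C)C(C)C)cc1 | intermediate
23 | 4-[(triisopropylsilyl)oxy]benzoic acid | CC(C)[Si](C(C)C)(C(C)C)Oc1ccc(cc1)C(=O)O | intermediate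
24 | acid chloride (not isolated): 4-[(triisopropylsilyl)oxy]benzoyl chloride | CC(C)[Si](C(C)C)(C(C)C)Oc1ccc(cc1)C(Cl)=O | intermediate
25 | (1R,4R,5R)-9,9-(ethylenedioxy)-4α-isopropyl-1β,8-dimethyl-5αH-hydroazul-6-en-4β-yl 4-[(triisopropylsilyl)oxy]benzoate | CC1C=C[C@@H]2[C@](C)(CC[C@@]2(OC(=O)c2ccc(O[Si](C(C)C)(C(C)C)C(C)C)cc2)C(C)C)CC13OCCO3 | intermediate
26 | (1R,4R,5R)-4α-isopropyl-1β,8-dimethyl-9-oxo-5αH-hydroazul-6-en-4β-yl 4-[(triisopropylsilyl)oxy]benzoate | CC1C=C[C@@H]2[C@](C)(CC[C@@]2(OC(=O)c2ccc(O[Si](C(C)C)(C(C)C)C(C)C)cc2)C(C)C)CC1=O | intermediate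
27 | (1R,4R,5S,6R,7S)-6α,7α-epoxy-4α-isopropyl-1β,8-dimethyl-9-oxo-5αH-hydroazulen-4β-yl 4-[(triisopropylsilyl)oxy]benzoate | CC1[C@@H]3O[C@@H]3[C@@H]2[C@](C)(CC[C@@]2(OC(=O)c2ccc(O[Si](C(C)C)(C(C)C)C(C)C)cc2)C(C)C)CC1=O | intermediate
28 | silyl ether (not isolated): (1R,4R,5S,6S)-6α-hydroxy-4α-isopropyl-1β,8-dimethyl-9-oxo-5αH-hydroazul-7-en-4β-yl 4-[(triisopropylsilyl)oxy]benzoate | CC1=C[C@H](O)[C@@H]2[C@](C)(CC[C@@]2(OC(=O)c2ccc(O[Si](C(C)C)(C(C)C)C(C)C)cc2)C(C)C)CC1=O | intermediate
29 | (1R,3aR,8S,8aS)-8-hydroxy-3a,6-dimethyl-5-oxo-1-(propan-2-yl)-1,2,3,3a,4,5,8,8a-octahydroazulen-1-yl 4-hydroxybenzoate; in daucane locants (1R,4R,5S,6S) | CC1=C[C@H](O)[C@@H]2[C@](C)(CC[C@@]2(OC(=O)c2ccc(O)cc2)C(C)C)CC1=O | target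

## Step count and least certain steps

Total: 18 steps. Longest linear sequence: 17 steps (steps 1 to 13 and 15 to 18); step 14 is a one-step branch.

**Step 9 (key step).** Loss of CO from the acyl rhodium hydride may outrun insertion of the hindered trisubstituted C5=C6 alkene. Reductive elimination may occur at C6 instead of C8. The rhodium hydride may also move the new C6=C7 double bond into conjugation with C9. Fallback, from 15 back to 16: condensation of 15 with 2-amino-3-methylpyridine gives the aldimine F1. With [RhCl(PPh3)3] in toluene at 130 °C the pyridine nitrogen directs C–H activation to an iminoacyl rhodium hydride, which cannot lose CO and should follow the same hydride transfer and allyl shift to the cyclic ketimine F2. Hydrolysis on wet silica gel gives 16.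

**Step 13.** The reagent may attack the β face, or enolisation towards C5 may erase the ring-fusion configuration.

**Step 15.** Acylation of the very hindered alkoxide may stall, or the alkoxide may take the silyl group from the aryl silyl ether. Fallback, from 20 back to 25, forming the ester at palladium instead: 4-iodophenol is silylated to (4-iodophenoxy)triisopropylsilane F3. The sodium alkoxide of 20 (NaH) is carbonylated with F3 under CO (1 atm) with Pd(OAc)2 and Xantphos in toluene at 80 °C, the known alkoxycarbonylation of aryl iodides that also works with tertiary alkoxides. This gives 25.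

**Step 16.** Acid may move C6=C7 into conjugation with C9 before or after the hindered ketal is hydrolysed. Fallback, from 25 back to 28, accepting the migration:
- Aqueous HCl in THF takes 25 fully to the conjugated enone F4 (C7=C8, C6 as CH2).
- t-BuMe2SiOTf and Et3N under equilibrating conditions give the extended silyl dienol ether F5.
- m-CPBA with NaHCO3 at −20 °C (vinylogous Rubottom oxidation) should attack C6 from the α face and give 28 after work-up; only the fluoride part of step 18 is then needed.

**Step 17.** Facial selectivity may be poor, above all for the C8 epimer whose methyl group lies on the α face next to C7. Fallback, from 26 back to 28, correcting C6 afterwards: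
- The 6β,7β-epoxide F6 is opened with DBU to the 6β-alcohol F7.
- Mitsunobu reaction with 4-nitrobenzoic acid (PPh3, diisopropyl azodicarboxylate) inverts C6 to the 6α 4-nitrobenzoate F8.
- K2CO3 in MeOH at 0 °C cleaves the secondary nitrobenzoate, while the tertiary ester is inert, and gives 28; any loss of the aryl silyl ether at this point leads to 29 directly.

## Further compounds

F1 | step 9 | (E)-N-(3-methylpyridin-2-yl)aldimine of 15 | Cc1cccnc1/N=C/C[C@@]1(C)CC[C@H](O[Si](C)(C)C(C)(C)C)/C1=C/C=C/C
F2 | step 9 | N-(3-methylpyridin-2-yl)ketimine of 16 | CC1C=C[C@@H]2[C@](C)(CC[C@@H]2O[Si](C)(C)C(C)(C)C)CC1=Nc1ncccc1C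
F3 | step 15 | (4-iodophenoxy)triisopropylsilane | CC(C)[Si](C(C)C)(C(C)C)Oc1ccc(I)cc1
F4 | step 16 | 4α-isopropyl-1β,8-dimethyl-9-oxo-5αH-hydroazul-7-en-4β-yl 4-[(triisopropylsilyl)oxy]benzoate | CC1=CC[C@@H]2[C@](C)(CC[C@@]2(OC(=O)c2ccc(O[Si](C(C)C)(C(C)C)C(C)C)cc2)C(C)C)CC1=O
F5 | step 16 | 9-(tert-butyldimethylsilyloxy)-6,8-diene from F4 | CC=1C=C[C@@H]2[C@](C)(CC[C@@]2(OC(=O)c2ccc(O[Si](C(C)C)(C(C)C)C(C)C)cc2)C(C)C)CC=1O[Si](C)(C)C(C)(C)C
F6 | step 17 | 6β,7β-epoxide, C6/C7 epimer of 27 | CC1[C@H]3O[C@H]3[C@@H]2[C@](C)(CC[C@@]2(OC(=O)c2ccc(O[Si](C(C)C)(C(C)C)C(C)C)cc2)C(C)C)CC1=O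
F7 | step 17 | 6β-hydroxy epimer of 28 | CC1=C[C@@H](O)[C@@H]2[C@](C)(CC[C@@]2(OC(=O)c2ccc(O[Si](C(C)C)(C(C)C)C(C)C)cc2)C(C)C)CC1=O
F8 | step 17 | 6α 4-nitrobenzoate of 28 | CC1=C[C@H](OC(=O)c3ccc(cc3)[N+](=O)[O-])[C@@H]2[C@](C)(CC[C@@]2(OC(=O)c2ccc(O[Si](C(C)C)(C(C)C)C(C)C)cc2)C(C)C)CC1=O
A1 | alternative 1 | 1-diazo-4-(3-methoxy-4-methylphenyl)butan-2-one | COc1cc(CCC(=O)C=[N+]=[N-])ccc1C
A2 | alternative 1 | 5-methoxy-6-methyl-3,8a-dihydro-2H-azulen-1-one, single 8a epimer | COC1=C(C)C=C[C@H]2C(=O)CCC2=C1
A3 | alternative 2 | (R)-4-[(tert-butyldimethylsilyl)oxy]-2-methylcyclopent-2-en-1-one | CC1=C[C@H](O[Si](C)(C)C(C)(C)C)CC1=O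
A4 | alternative 2 | tert-butyl 2-(1-methyl-2-oxo-4-silyloxy-5-vinylcyclopentyl)acetate, all-trans, silyl = tert-butyldimethylsilyl | C=C[C@@H]1[C@](C)(C(=O)C[C@H]1O[Si](C)(C)C(C)(C)C)CC(=O)OC(C)(C)C
A5 | alternative 3 | methyl 2-[(7-methyl-1,4-dioxaspiro[4.6]undec-7-en-8-yl)carbonyl]prop-2-enoate | C=C(C(=O)OC)C(=O)C1=C(C)CC2(OCCO2)CCC1
A6 | alternative 3 | bicyclic C5=C6 enone with C4 ketone, C3 methyl ester and C9 dioxolane | COC(=O)C1C[C@]2(C)CC3(OCCO3)CCC=C2C1=O
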